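**Retrosynthetic overview**
1. The isoflavone is cut at C3–C1' and O1–C2 in one operation. This gives an o-hydroxyaryl enaminone (nucleophilic alpha carbon) and a "3-hydroxy-2-methoxyphenyl cation".
2. That cation is dearomatised guaiacol (6-acetoxy-6-methoxycyclohexa-2,4-dienone), a phenol-derived enolonium equivalent. Both carbons joined are natively nucleophilic. Re-aromatisation puts the free 3'-OH and the 2'-OMe in place, so no protecting group is needed.
3. The enaminone comes from 6-hydroxy-2,3,4-trimethoxyacetophenone and DMF dimethyl acetal (which supplies C2). The acetophenone comes from 3,4,5-trimethoxyphenol by ortho-acylation.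
4. Ring order: rings A and B are bought as arenes, and ring B is dearomatised and re-aromatised in the key step. The pyranone ring closes last, in the same flask as the key bond.

Assumption: the target has no stereocentre and no hindered axis (only one ortho substituent on ring B flanks the C3–C1' bond), so it is achiral and no enantiocontrol is needed. The one stereocentre on the route, in the dearomatised guaiacol intermediate, is racemic and is erased on re-aromatisation.

**Step 1**
Reactants: 1 3,4,5-trimethoxyphenol
Product: 2 1-(6-hydroxy-2,3,4-trimethoxyphenyl)ethan-1-one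
Conditions: Ac2O (1.5 equiv), BF3·OEt2 (solvent), 80 °C, 2 h; then H2O
Reagents that add atoms: acetic anhydride, CC(=O)OC(C)=O
Why: This is an O-acetylation/Fries rearrangement (Friedel–Crafts ortho-acylation) in which the para position is blocked and the two ortho positions are equivalent, so only 2 can form, chelation of the product prevents a second acylation, and no stereocentre is made.

**Step 2**
Reactants: 2 1-(6-hydroxy-2,3,4-trimethoxyphenyl)ethan-1-one
Product: 3 (E)-3-(dimethylamino)-1-(6-hydroxy-2,3,4-trimethoxyphenyl)prop-2-en-1-one
Conditions: Me2NCH(OMe)2 (2 equiv), toluene, 95 °C, 3 h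
Reagents that add atoms: N,N-dimethylformamide dimethyl acetal, COC(OC)N(C)C
Why: This is an amide-acetal aminomethylenation of a methyl ketone (enaminone condensation) in which the hydrogen-bonded phenol is left alone and the E alkene is the thermodynamic product.

**Step 3**
Reactants: 3 (E)-3-(dimethylamino)-1-(6-hydroxy-2,3,4-trimethoxyphenyl)prop-2-en-1-one; 4 guaiacol (2-methoxyphenol)
Product: 7 3-(3-hydroxy-2-methoxyphenyl)-5,6,7-trimethoxy-4H-chromen-4-one, via orthoquinol acetate 5 (not isolated), via alpha-aryl enaminone 6 (not isolated)
Conditions: 4 (2.0 equiv), PhI(OAc)2 (1.9 equiv), CH2Cl2, −78 to 0 °C, 1 h; then 3 (1.0 equiv), 0 °C to rt, 16 h; then 40 °C, 2 h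
Reagents that add atoms: (diacetoxyiodo)benzene, CC(=O)OI(OC(C)=O)c1ccccc1 (acetoxy group of 5, lost again on the way to 7)
Why: Proposed new method: the trivalent iodine reagent dearomatises guaiacol by Wessely-type ortho-acetoxylation at the methoxy-bearing carbon to the linearly conjugated dienone 5, an enolonium-type equivalent of the 3-hydroxy-2-methoxyphenyl cation whose best acceptor site is C5 next to the acetal carbon (the terminus that also binds the nucleophilic carbon of enol ethers in their cycloadditions to such dienones); the alpha carbon of 3 adds there in a 1,6 sense as enaminones add to quinones in the Nenitzescu reaction; loss of AcOH (a better leaving group than methoxide, so OMe stays) re-aromatises ring B to 6; the phenol of ring A then closes onto the vinylogous amide with loss of Me2NH, as in the known electrophile-triggered chromone annulations of o-hydroxyaryl enaminones; the closest known reaction types are the Michael addition/re-aromatisation of indoles and electron-rich arenes on masked o-benzoquinones and the Nenitzescu addition; all oxidant is consumed before 3 enters, the liberated AcOH is the only acid (which disfavours ionisation of 5), and the stereocentre of racemic 5 disappears on aromatisation.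

**Compound list**
1 | 3,4,5-trimethoxyphenol | COc1cc(O)cc(OC)c1OC | starting material
2 | 1-(6-hydroxy-2,3,4-trimethoxyphenyl)ethan-1-one | CC(=O)c1c(O)cc(OC)c(OC)c1OC | intermediate
3 | (E)-3-(dimethylamino)-1-(6-hydroxy-2,3,4-trimethoxyphenyl)prop-2-en-1-one | CN(C)/C=C/C(=O)c1c(O)cc(OC)c(OC)c1OC | intermediate
4 | guaiacol (2-methoxyphenol) | COc1ccccc1O | starting material
5 | 6-acetoxy-6-methoxycyclohexa-2,4-dien-1-one (orthoquinol acetate, racemic, not isolated) | COC1(OC(C)=O)C=CC=CC1=O | intermediate
6 | 3-(dimethylamino)-2-(3-hydroxy-2-methoxyphenyl)-1-(6-hydroxy-2,3,4-trimethoxyphenyl)prop-2-en-1-one (alkene geometry undefined, not isolated) | CN(C)C=C(c1cccc(O)c1OC)C(=O)c1c(O)cc(OC)c(OC)c1OC | intermediate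
7 | 3-(3-hydroxy-2-methoxyphenyl)-5,6,7-trimethoxy-4H-chromen-4-one (3'-hydroxy-2',5,6,7-tetramethoxyisoflavone, achiral) | COc1cc2occ(-c3cccc(O)c3OC)c(=O)c2c(OC)c1OC | target

**Totals**
Total step count: 3. Longest linear sequence: 3 (1 → 2 → 3 → 7). Compound 4 enters in the last step.

**Steps most likely to fail**

Step 3 carries the highest risk. The possible failure modes are:
- Compound 5 may dimerise, or guaiacol may be oxidised at its free para position.
- The enaminone may attack C3 of 5, or the para carbon after ionisation of the acetate. Either would give a ring B regioisomer.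
- The first adduct may collapse to a formal [4+2] adduct instead of re-aromatising.
- The hindered donor may simply be too slow.

The fallback sets out from 2 (with 5 made from 4 exactly as in step 3) and returns at 7. It keeps the dearomatised guaiacol acceptor but separates bond formation from ring closure. Compound 2 is silylated on both oxygens (Me3SiOTf, Et3N, CH2Cl2, 0 °C) to the silyl enol ether 1-(2,3,4-trimethoxy-6-trimethylsilyloxyphenyl)-1-trimethylsilyloxyethene F1, a smaller and unhindered donor. Mukaiyama–Michael 1,6-addition of it to 5 (Me3SiOTf 10 mol %, CH2Cl2, −78 °C), loss of acetate and a dilute HCl work-up give the deoxybenzoin 2-(3-hydroxy-2-methoxyphenyl)-1-(6-hydroxy-2,3,4-trimethoxyphenyl)ethan-1-one F2. Its ring B pattern can be checked before going on. One-carbon insertion with DMF, BF3·OEt2 and MsCl (70 °C), which tolerates free phenols, then closes the pyranone ring to 7.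

Step 1 comes next. BF3 can cleave the methoxy group next to the new ketone, or the reaction can stop at the aryl acetate. The fallback sets out from 1 and returns at 2. It replaces the acylium electrophile by a nitrilium one in a Houben–Hoesch reaction. MeCN, ZnCl2 and HCl gas in Et2O at 0 °C precipitate 1-(6-hydroxy-2,3,4-trimethoxyphenyl)ethan-1-iminium chloride F3. Hot water hydrolyses this salt to 2 without any strong Lewis acid at high temperature.

Step 2 is the least risky. The acetal can O-methylate the phenol, or the enaminone can lose Me2NH early to give the 3-unsubstituted chromone. The fallback sets out from 2 and returns at 3. Claisen formylation (HCO2Et, NaH, THF, 0 °C to rt) gives the formyl ketone in its ring-closed form, 2-hydroxy-5,6,7-trimethoxychroman-4-one F4. Dimethylamine in EtOH at rt opens and condenses this to 3.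

**Further compounds**
F1 | step 3 | 1-(2,3,4-trimethoxy-6-trimethylsilyloxyphenyl)-1-trimethylsilyloxyethene | C=C(O[Si](C)(C)C)c1c(O[Si](C)(C)C)cc(OC)c(OC)c1OC
F2 | step 3 | 2-(3-hydroxy-2-methoxyphenyl)-1-(6-hydroxy-2,3,4-trimethoxyphenyl)ethan-1-one | COc1c(O)cccc1CC(=O)c1c(O)cc(OC)c(OC)c1OC
F3 | step 1 | 1-(6-hydroxy-2,3,4-trimethoxyphenyl)ethan-1-iminium chloride | CC(=[NH2+])c1c(O)cc(OC)c(OC)c1OC.[Cl-]
F4 | step 2 | 2-hydroxy-5,6,7-trimethoxychroman-4-one (racemic hemiacetal) | COc1cc2OC(O)CC(=O)c2c(OC)c1OC
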